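**Retrosynthetic overview**
1. The C7–O(acyl) bond and the C7 stereocentre are made last: catalytic enantioselective acyloxylation of the enolate of isochromenone 9 (from benzopyrylium salt 7) with didecanoyl peroxide 8 under chiral ammonium ion-pair catalysis, so ester and stereocentre arrive together.
2. Pyran ring (O2–C3 bond): 6-endo cycloisomerisation of o-alkynylbenzaldehyde 6 to the 2-benzopyrylium salt 7.
3. C4a–C4 bond: Sonogashira coupling of aryl bromide 4 with non-1-yne 5.
4. Arene substituents: C-methylation and Vilsmeier formylation of 5-bromoresorcinol 1.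
5. Ring order: benzene ring bought, pyrylium ring closed in step 4, carbocycle dearomatised as the stereocentre is set in step 5.

Assumption: didecanoyl peroxide (CAS 762-12-9, sold as a polymerisation initiator) counts as a commercial starting material.

The target is (7R): at C7 the CIP order is O-acyl > C8 > C6 > CH3. The route has not been run; step 5 is a proposed reaction, and its level and sense of induction must be checked on the first run.

**Step 1**
Reactants: 1 5-bromobenzene-1,3-diol (5-bromoresorcinol)
Product: 3 2-bromo-4,6-dihydroxybenzaldehyde, via aryl iminium chloride 2 (not isolated)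
Conditions: POCl3 (1.3 equiv), DMF (1.5 equiv), MeCN, 0 °C → rt; then H2O, 50 °C
Reagents that add atoms: N,N-dimethylformamide CN(C)C=O; water O
Why: Vilsmeier–Haack formylation: the chloroiminium ion attacks the ring carbon para to one OH and ortho to the other (next to Br), the same site selectivity by which orcinol gives orcylaldehyde, and hydrolysis of iminium 2 releases the aldehyde.

**Step 2**
Reactants: 3 2-bromo-4,6-dihydroxybenzaldehyde
Product: 4 6-bromo-2,4-dihydroxy-3-methylbenzaldehyde
Conditions: KOH (2.1 equiv), MeI (1.2 equiv), MeOH, 0 → 50 °C
Reagents that add atoms: iodomethane CI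
Why: C-alkylation of a resorcinol phenoxide in a protic solvent: the carbon flanked by both oxygens is the most nucleophilic ring position and the other free carbon is shielded by Br, as in the standard C-methylation of 2,4-dihydroxybenzaldehydes.

**Step 3**
Reactants: 4 6-bromo-2,4-dihydroxy-3-methylbenzaldehyde; 5 non-1-yne
Product: 6 2,4-dihydroxy-3-methyl-6-(non-1-yn-1-yl)benzaldehyde
Conditions: PdCl2(PPh3)2 (3 mol%), CuI (6 mol%), Et3N (4 equiv), DMF, 60 °C
Reagents that add atoms: none
Why: Sonogashira coupling: oxidative addition is helped by the ortho formyl group, free phenols are tolerated, and no OH sits ortho to the new alkyne, so benzofuran closure cannot compete.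

**Step 4**
Reactants: 6 2,4-dihydroxy-3-methyl-6-(non-1-yn-1-yl)benzaldehyde
Product: 7 3-heptyl-6,8-dihydroxy-7-methylisochromenylium (2-benzopyrylium) trifluoroacetate
Conditions: Au(OAc)3 (5 mol%), TFA/ClCH2CH2Cl (1:10), rt, 10 min; evaporate, strip with PhMe, triturate (dry Et2O/pentane), use at once
Reagents that add atoms: trifluoroacetic acid OC(=O)C(F)(F)F
Why: Gold(III)-catalysed 6-endo-dig cycloisomerisation of an o-alkynylbenzaldehyde: the formyl oxygen, made electron-rich by the ortho and para OH groups, adds to the gold-bound alkyne and protodeauration in TFA leaves the aromatic 2-benzopyrylium salt.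

**Step 5**
Reactants: 7 3-heptyl-6,8-dihydroxy-7-methylisochromenylium trifluoroacetate; 8 didecanoyl peroxide
Product: 10 (7R)-3-heptyl-7-methyl-6,8-dioxo-7,8-dihydro-6H-isochromen-7-yl decanoate, via anhydrobase 9 (not isolated)
Conditions: N-(9-anthracenylmethyl)cinchonidinium chloride (10 mol%), K2HPO4 (anhydrous powder, 3 equiv), 4 Å MS, PhMe/CH2Cl2 (4:1), Ar (degassed), −30 °C; 8 (1.3 equiv) added over 2 h
Reagents that add atoms: none
Why: Proposed new method: phase-transfer-catalysed enantioselective dearomative α-acyloxylation with an aliphatic diacyl peroxide — K2HPO4 removes TFA and then the enol proton, so 7 becomes anhydrobase 9 and its enolate, a vinylogous 2-methyl-1,3-diketonate whose most nucleophilic carbon is C7; this enolate enters the organic phase as a contact ion pair with the chiral ammonium cation, whose C9–OH hydrogen-bonds a carbonyl of 8, and C7 attacks the O–O bond (SN2 at oxygen, decanoate leaving) from the face left open by the anthracenyl and quinoline walls, in the working model the face on which C8 → C6 → CH3 runs clockwise when seen from the incoming oxygen, which gives 7R (the pseudo-enantiomeric cinchoninium salt reverses the sense if needed); closest known reaction types are the organocatalytic and phase-transfer enantioselective α-benzoyloxylation of β-keto carbonyls and 3-substituted oxindoles with benzoyl peroxide, and the racemic lead tetraacetate (Wessely) acetoxylation of 2-benzopyrylium salts at the same carbon.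

**Compound list**
1 | 5-bromobenzene-1,3-diol (5-bromoresorcinol) | Oc1cc(O)cc(Br)c1 | starting material
2 | N-[(2-bromo-4,6-dihydroxyphenyl)methylidene]-N-methylmethanaminium chloride (aryl iminium chloride) | C[N+](C)=Cc1c(Br)cc(O)cc1O.[Cl-] | intermediate
3 | 2-bromo-4,6-dihydroxybenzaldehyde | O=Cc1c(Br)cc(O)cc1O | intermediate
4 | 6-bromo-2,4-dihydroxy-3-methylbenzaldehyde | Cc1c(O)cc(Br)c(C=O)c1O | intermediate
5 | non-1-yne | C#CCCCCCCC | starting material
6 | 2,4-dihydroxy-3-methyl-6-(non-1-yn-1-yl)benzaldehyde | CCCCCCCC#Cc1cc(O)c(C)c(O)c1C=O | intermediate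
7 | 3-heptyl-6,8-dihydroxy-7-methylisochromenylium trifluoroacetate | CCCCCCCc1cc2cc(O)c(C)c(O)c2c[o+]1.[O-]C(=O)C(F)(F)F | intermediate
8 | didecanoyl peroxide | CCCCCCCCCC(=O)OOC(=O)CCCCCCCCC | starting material
9 | 3-heptyl-8-hydroxy-7-methyl-6H-isochromen-6-one (anhydrobase of 7) | CCCCCCCC1=CC2=CC(=O)C(C)=C(O)C2=CO1 | intermediate
10 | (7R)-3-heptyl-7-methyl-6,8-dioxo-7,8-dihydro-6H-isochromen-7-yl decanoate | CCCCCCCCCC(=O)O[C@]1(C)C(=O)C=C2C=C(CCCCCCC)OC=C2C1=O | target

**Step count**
Total steps: 5. Longest linear sequence: 5 (1 → 3 → 4 → 6 → 7 → 10).

**Steps most likely to fail (in route order; step 5 is the most uncertain)**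

Step 1. The free bromoresorcinol may formylate partly between the two OH groups or give a low yield. The fallback sets out from 1 and comes back at 3. Compound 1 is O-methylated (MeI, K2CO3, acetone) to 1-bromo-3,5-dimethoxybenzene F1. Vilsmeier formylation (POCl3, DMF, 80 °C) then gives, through the aryl iminium chloride F2 and aqueous hydrolysis, 2-bromo-4,6-dimethoxybenzaldehyde F3. BBr3 (CH2Cl2, −78 °C → rt) cleaves both ethers to give 3. This protect, formylate, deprotect sequence is established chemistry.

Step 4. The catalysis itself is dependable; the risk is isolating the hygroscopic, water-sensitive salt 7 free of excess TFA. The fallback sets out from 6 and comes back at 7. The cycloisomerisation mixture is quenched with water and NaHCO3, which opens the pyrylium to the bench-stable keto-aldehyde 2,4-dihydroxy-3-methyl-6-(2-oxononyl)benzaldehyde F4. F4 is chromatographed and stored. Just before step 5 it is cyclodehydrated (TFA, trifluoroacetic anhydride, CH2Cl2, 0 °C) and evaporated to give 7, the classical closure of a 2-(2-oxoalkyl)benzaldehyde to a 2-benzopyrylium salt.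

Step 5 (the proposed new reaction). Possible failure modes:
- a racemic background reaction of neutral 9 or of the potassium enolate at the solid surface;
- electron transfer to 8 followed by decarboxylation, giving C-nonylation instead of acyloxylation;
- acyl transfer to the enolate oxygen;
- low or reversed facial selectivity.

The quaternary chloride catalyst was chosen because free tertiary amines and bromide or iodide are oxidised by diacyl peroxides. Oxygen is excluded because the enolate autoxidises.

The fallback uses known chemistry, sets out from 7 and comes back at 10. Aqueous NaHCO3 in EtOAc opens 7 to 2,4-dihydroxy-3-methyl-6-(2-oxononyl)benzaldehyde F4. An FAD-dependent monooxygenase (chosen by screening for the 7R alcohol F6; clarified lysate, NADP+, glucose-6-phosphate and its dehydrogenase for recycling, air, phosphate buffer pH 8, 30 °C) hydroxylates the methyl-bearing ring carbon to the dienone (S)-2,3-dihydroxy-3-methyl-4-oxo-6-(2-oxononyl)cyclohexa-1,5-diene-1-carbaldehyde F5. F5 closes and loses water in the assay to (7R)-3-heptyl-7-hydroxy-7-methyl-6H-isochromene-6,8(7H)-dione F6. The spatial arrangement is unchanged; the descriptor changes only because the CIP ranking of the two ring neighbours changes. Such enzymes accept this substrate family as I recall it, though the heptyl chain is untested. Decanoyl chloride, Et3N and DMAP (CH2Cl2, 0 °C) then acylate the tertiary alcohol of F6 to give 10. The same material, its configuration established at F6 by circular dichroism, serves as the reference for assigning the sense of induction in step 5 by chiral HPLC.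

**Further compounds**
F1 | step 1 | 1-bromo-3,5-dimethoxybenzene | COc1cc(Br)cc(OC)c1
F2 | step 1 | N-[(2-bromo-4,6-dimethoxyphenyl)methylidene]-N-methylmethanaminium chloride | C[N+](C)=Cc1c(Br)cc(OC)cc1OC.[Cl-]
F3 | step 1 | 2-bromo-4,6-dimethoxybenzaldehyde | COc1cc(Br)c(C=O)c(OC)c1
F4 | step 4 | 2,4-dihydroxy-3-methyl-6-(2-oxononyl)benzaldehyde | CCCCCCCC(=O)Cc1cc(O)c(C)c(O)c1C=O
F5 | step 5 | (S)-2,3-dihydroxy-3-methyl-4-oxo-6-(2-oxononyl)cyclohexa-1,5-diene-1-carbaldehyde | O[C@]1(C)C(=O)C=C(CC(=O)CCCCCCC)C(C=O)=C1O
F6 | step 5 | (7R)-3-heptyl-7-hydroxy-7-methyl-6H-isochromene-6,8(7H)-dione | O[C@]1(C)C(=O)C=C2C=C(CCCCCCC)OC=C2C1=O
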